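**Retrosynthetic overview**

1. 18 ← 17: the hexanoic acid is carried as a temporary six-membered enol lactone (ring B) onto the ring A oxygen beside the side-chain carbon, and is hydrolysed last.
2. 17 ← 15 (key step): in one flask the aromatic 1,1-dimethylallyl ether 15 undergoes a dearomative Claisen shift (quaternary carbon, relayed from the lactone stereocentre) and then a catalytic oxa-Michael closure of ring C through the O–CH(CH3) bond (both methyl-bearing carbons).
3. 15 ← 12 + 5: Negishi union of the iodoarene with a chiral alkylzinc (stereocentre from a copper-catalysed asymmetric SN2' alkylation); 12 comes from commercial 5,7-dihydroxy-4-propylcoumarin by asymmetric conjugate reduction, C8 tigloylation and C6 iodination.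
4. Ring order: ring B (present in the coumarin) → ring A dearomatized → ring C closed → ring B opened.
5. Enabling feature: in ring A the tigloyl-bearing carbon lies between two enol-type oxygens (a 2-acylcyclohexane-1,3-dione array); the oxygen toward the side chain is locked in ring B, so only the acidic enol O–H beside the quaternary carbon, hydrogen-bonded to the tigloyl C=O, can add 6-endo to the enone β-carbon.

Key step: step 10

Remark on locants: intermediates are numbered as 3,4-dihydro-2H-chromen-2-ones (ring B: O1, C2, C3, C4; ring A: C4a to C8a); atoms of the pyranone ring C carry primes (O1' on C7, C4' on C8).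
Remark on catalyst sense: the ligand enantiomers in steps 2 and 5 and the alkaloid in step 10 are chosen by analogy with related substrates; the mirror-image ligand (or quinidine) is to be used if a first trial shows the opposite sense.

**Route**

Step 1
Reactants: 1 4-bromo-2-methylbut-1-ene
Product: 2 (3-methylbut-3-en-1-yl)magnesium bromide
Conditions: Mg turnings, I2 (cat.), Et2O, reflux; used as a titrated solution
Reagents that add atoms: magnesium, [Mg]
Why: Grignard formation by magnesium insertion into the primary C–Br bond, the homoallyl/cyclopropylcarbinyl equilibrium of this reagent being degenerate so that one constitution results.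

Step 2
Reactants: 3 (E)-1,4-dibromo-2-methylbut-2-ene; 2 (3-methylbut-3-en-1-yl)magnesium bromide
Product: 4 (3S)-3-(bromomethyl)-2,6-dimethylhepta-1,6-diene
Conditions: CuBr·SMe2 (3 mol%), (R,R)-Taniaphos (3.5 mol%), CH2Cl2, −78 °C, slow addition of 2 (1.1 equiv)
Reagents that add atoms: 2 (3-methylbut-3-en-1-yl)magnesium bromide, C=C(C)CC[Mg]Br
Why: Copper-catalysed asymmetric allylic alkylation (anti SN2') in which the alkylcopper species should add to the CH terminus rather than to the methyl-bearing carbon, expelling the bromide of the CH2 group on the methyl-bearing carbon to unveil the isopropenyl group, with the chiral diphosphine on copper setting the stereocentre and the remaining non-allylic primary bromide inert at −78 °C.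

Step 3
Reactants: 4 (3S)-3-(bromomethyl)-2,6-dimethylhepta-1,6-diene
Product: 5 [(2S)-5-methyl-2-(prop-1-en-2-yl)hex-5-en-1-yl]zinc bromide
Conditions: Zn dust (activated with BrCH2CH2Br and Me3SiCl), LiCl, THF, 45 °C; solution titrated with I2 and used directly
Reagents that add atoms: zinc, [Zn]
Why: LiCl-promoted direct zinc insertion into a primary alkyl bromide should give the alkylzinc bromide without touching the stereocentre, which is β to the metal.

Step 4
Reactants: 6 5,7-dihydroxy-4-propyl-2H-chromen-2-one
Product: 7 5,7-bis(tert-butyldimethylsilyloxy)-4-propyl-2H-chromen-2-one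
Conditions: TBSCl (2.4 equiv), imidazole (5 equiv), DMF, rt
Reagents that add atoms: tert-butyldimethylsilyl chloride, CC(C)(C)[Si](C)(C)Cl
Why: Standard silylation of both phenols, which masks the acidic O–H groups that would otherwise quench the CuH catalyst of step 5.

Step 5
Reactants: 7 5,7-bis(tert-butyldimethylsilyloxy)-4-propyl-2H-chromen-2-one
Product: 9 (4S)-5,7-dihydroxy-4-propyl-3,4-dihydro-2H-chromen-2-one, via bis-silyl dihydrocoumarin 8 (not isolated)
Conditions: Cu(OAc)2·H2O (3 mol%), (R)-DTBM-SEGPHOS (3 mol%), (EtO)2MeSiH (2 equiv), t-BuOH (1.2 equiv), PhMe, 0 °C to rt; then HF·pyridine, THF, 0 °C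
Reagents that add atoms: none
Why: CuH-catalysed asymmetric conjugate reduction of the β,β-disubstituted unsaturated lactone (a reaction type known for 4-substituted coumarins) should deliver hydride to C4 within the chiral bisphosphine pocket and so set the 4S centre, after which fluoride cleaves the aryl silyl ethers.

Step 6
Reactants: 9 (4S)-5,7-dihydroxy-4-propyl-3,4-dihydro-2H-chromen-2-one; 10 (E)-2-methylbut-2-enoyl chloride (tigloyl chloride)
Product: 11 (4S)-5,7-dihydroxy-8-[(E)-2-methylbut-2-enoyl]-4-propyl-3,4-dihydro-2H-chromen-2-one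
Conditions: AlCl3 (4 equiv), PhNO2/ClCH2CH2Cl, 0 °C to rt; cold aq. HCl work-up
Reagents that add atoms: 10 (E)-2-methylbut-2-enoyl chloride, C/C=C(\C)C(=O)Cl
Why: Friedel–Crafts acylation of the phloroglucinol-type ring, expected at C8 (between the 7-OH and the ring oxygen) by analogy with 5,7-dihydroxy-4-alkylcoumarins because C6 is flanked by two aluminium phenoxides, with retention of the E enone.

Step 7
Reactants: 11 (4S)-5,7-dihydroxy-8-[(E)-2-methylbut-2-enoyl]-4-propyl-3,4-dihydro-2H-chromen-2-one
Product: 12 (4S)-5,7-dihydroxy-6-iodo-8-[(E)-2-methylbut-2-enoyl]-4-propyl-3,4-dihydro-2H-chromen-2-one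
Conditions: N-iodosuccinimide (1.05 equiv), MeCN, 0 °C, dark
Reagents that add atoms: N-iodosuccinimide, O=C1CCC(=O)N1I
Why: Electrophilic aromatic iodination at C6, the only free and doubly hydroxyl-activated ring position, the electron-poor enone being left alone.

Step 8
Reactants: 12 (4S)-5,7-dihydroxy-6-iodo-8-[(E)-2-methylbut-2-enoyl]-4-propyl-3,4-dihydro-2H-chromen-2-one; 5 [(2S)-5-methyl-2-(prop-1-en-2-yl)hex-5-en-1-yl]zinc bromide
Product: 13 (4S)-5,7-dihydroxy-8-[(E)-2-methylbut-2-enoyl]-6-[(2R)-5-methyl-2-(prop-1-en-2-yl)hex-5-en-1-yl]-4-propyl-3,4-dihydro-2H-chromen-2-one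
Conditions: Pd(OAc)2 (4 mol%), SPhos (8 mol%), THF, 25 °C, 5 (2.5 equiv) added over 1 h; aq. NH4Cl
Reagents that add atoms: 5 [(2S)-5-methyl-2-(prop-1-en-2-yl)hex-5-en-1-yl]zinc bromide, C=C(C)CC[C@H](C[Zn]Br)C(=C)C
Why: Negishi sp2–sp3 cross-coupling, which tolerates ketone, lactone and (with slow addition of excess zinc reagent) free phenols, the bulky biarylphosphine favouring reductive elimination over β-hydride elimination and the stereocentre being untouched (its descriptor changes from S to R only through CIP priorities).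

Step 9
Reactants: 13 (4S)-5,7-dihydroxy-8-[(E)-2-methylbut-2-enoyl]-6-[(2R)-5-methyl-2-(prop-1-en-2-yl)hex-5-en-1-yl]-4-propyl-3,4-dihydro-2H-chromen-2-one; 14 tert-butyl 2-methylbut-3-en-2-yl carbonate
Product: 15 (4S)-7-hydroxy-8-[(E)-2-methylbut-2-enoyl]-5-[(2-methylbut-3-en-2-yl)oxy]-6-[(2R)-5-methyl-2-(prop-1-en-2-yl)hex-5-en-1-yl]-4-propyl-3,4-dihydro-2H-chromen-2-one
Conditions: Pd(PPh3)4 (5 mol%), 14 (1.3 equiv), THF, 0 °C; rapid filtration through silica at 0 °C
Reagents that add atoms: 14 tert-butyl 2-methylbut-3-en-2-yl carbonate, C=CC(C)(C)OC(=O)OC(C)(C)C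
Why: Tsuji–Trost O-allylation of a phenol with a 1,1-dimethylallyl carbonate, which kinetically gives the tertiary (branched) aryl ether, should take place at the more acidic, non-chelated 5-OH while the 7-OH stays locked in its hydrogen bond to the tigloyl carbonyl.

Step 10
Reactants: 15 (4S)-7-hydroxy-8-[(E)-2-methylbut-2-enoyl]-5-[(2-methylbut-3-en-2-yl)oxy]-6-[(2R)-5-methyl-2-(prop-1-en-2-yl)hex-5-en-1-yl]-4-propyl-3,4-dihydro-2H-chromen-2-one
Product: 17 tricyclic enol lactone (4S,6R,2'R,3'S; ring C closed; full name in the compound list), via dearomatized tigloyl enol 16 (not isolated)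
Conditions: PhCl, 80 °C; then 0 °C, quinine (20 mol%)
Reagents that add atoms: none
Why: Proposed new method: heat first drives an aromatic Claisen rearrangement of the 1,1-dimethylallyl ether to C6 (the only ortho carbon whose dienone is stabilized as a chelated enol), which dearomatizes ring A and converts the 7-OH into the acidic enol of a β-triketone (16); quinine then forms a hydrogen-bonded ion pair with this enol and guides its oxygen onto the β-carbon of the tigloyl enone in a 6-endo-trig oxa-Michael closure of ring C, the closest known reactions being the dearomatizing Claisen shift of 2,6-disubstituted aryl 1,1-dimethylallyl ethers and the cinchona alkaloid-catalysed cyclization of o-tigloylphenols to cis-2,3-dimethylchroman-4-ones, which has not been shown for enols of dearomatized acylphloroglucinols. The quaternary carbon is controlled by the 4S centre of the temporary lactone: the tertiary ether group can only lie on the ring face opposite to the pseudo-axial peri propyl group, and the suprafacial [3,3] shift delivers the prenyl group to C6 on that face (6R). C2' is set by the catalyst (2'R expected by analogy with the phenol series) and C3' by kinetic protonation of the ring enolate anti to the pseudo-axial C2' methyl group, which gives the cis (2'R,3'S) pair. Regioselectivity rests on the lactone, which ties up the other oxygen flanking the acyl-bearing carbon so that only the C7 oxygen can cyclize, and the cis selectivity needs kinetic control, which the non-acidic product (it releases the catalyst) and the low temperature should secure. Telescoping avoids isolating 16, whose uncatalysed cyclization on silica would erode the stereocontrol.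

Step 11
Reactants: 17 tricyclic enol lactone (4S,6R,2'R,3'S)
Product: 18 (3S)-3-[(2R,3S,8R)-5-hydroxy-2,3-dimethyl-8-(3-methylbut-2-en-1-yl)-8-[(2R)-5-methyl-2-(prop-1-en-2-yl)hex-5-en-1-yl]-4,7-dioxo-3,4,7,8-tetrahydro-2H-chromen-6-yl]hexanoic acid
Conditions: LiOH·H2O (2.5 equiv), THF/H2O (3:1), 0 °C; then cold 1 M HCl to pH 3
Reagents that add atoms: lithium hydroxide, [Li+].[OH-]
Why: Saponification of the enol lactone, a vinylogous anhydride far more electrophilic than the vinylogous ester of ring C, should release the carboxylic acid and the ring A enol, and the resulting dianion resists deprotonation at C3', so the cis methyl pair should survive.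

**Compound list**

1 | 4-bromo-2-methylbut-1-ene | C=C(C)CCBr | starting material
2 | (3-methylbut-3-en-1-yl)magnesium bromide | C=C(C)CC[Mg]Br | intermediate
3 | (E)-1,4-dibromo-2-methylbut-2-ene | BrC/C(C)=C/CBr | starting material
4 | (3S)-3-(bromomethyl)-2,6-dimethylhepta-1,6-diene | C=C(C)CC[C@H](CBr)C(=C)C | intermediate
5 | [(2S)-5-methyl-2-(prop-1-en-2-yl)hex-5-en-1-yl]zinc bromide | C=C(C)CC[C@H](C[Zn]Br)C(=C)C | intermediate
6 | 5,7-dihydroxy-4-propyl-2H-chromen-2-one | CCCC1=CC(=O)Oc2cc(O)cc(O)c12 | starting material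
7 | 5,7-bis(tert-butyldimethylsilyloxy)-4-propyl-2H-chromen-2-one | CCCC1=CC(=O)Oc2cc(O[Si](C)(C)C(C)(C)C)cc(O[Si](C)(C)C(C)(C)C)c12 | intermediate
8 | (4S)-5,7-bis(tert-butyldimethylsilyloxy)-4-propyl-3,4-dihydro-2H-chromen-2-one | O=C1C[C@H](CCC)c2c(O[Si](C)(C)C(C)(C)C)cc(O[Si](C)(C)C(C)(C)C)cc2O1 | intermediate
9 | (4S)-5,7-dihydroxy-4-propyl-3,4-dihydro-2H-chromen-2-one | O=C1C[C@H](CCC)c2c(O)cc(O)cc2O1 | intermediate
10 | (E)-2-methylbut-2-enoyl chloride (tigloyl chloride) | C/C=C(\C)C(=O)Cl | starting material
11 | (4S)-5,7-dihydroxy-8-[(E)-2-methylbut-2-enoyl]-4-propyl-3,4-dihydro-2H-chromen-2-one | O=C1C[C@H](CCC)c2c(O)cc(O)c(C(=O)/C(C)=C/C)c2O1 | intermediate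
12 | (4S)-5,7-dihydroxy-6-iodo-8-[(E)-2-methylbut-2-enoyl]-4-propyl-3,4-dihydro-2H-chromen-2-one | O=C1C[C@H](CCC)c2c(O)c(I)c(O)c(C(=O)/C(C)=C/C)c2O1 | intermediate
13 | (4S)-5,7-dihydroxy-8-[(E)-2-methylbut-2-enoyl]-6-[(2R)-5-methyl-2-(prop-1-en-2-yl)hex-5-en-1-yl]-4-propyl-3,4-dihydro-2H-chromen-2-one | C=C(C)CC[C@H](Cc1c(O)c2[C@@H](CCC)CC(=O)Oc2c(C(=O)/C(C)=C/C)c1O)C(=C)C | intermediate
14 | tert-butyl 2-methylbut-3-en-2-yl carbonate | C=CC(C)(C)OC(=O)OC(C)(C)C | starting material
15 | (4S)-7-hydroxy-8-[(E)-2-methylbut-2-enoyl]-5-[(2-methylbut-3-en-2-yl)oxy]-6-[(2R)-5-methyl-2-(prop-1-en-2-yl)hex-5-en-1-yl]-4-propyl-3,4-dihydro-2H-chromen-2-one | C=C(C)CC[C@H](Cc1c(OC(C)(C)C=C)c2[C@@H](CCC)CC(=O)Oc2c(C(=O)/C(C)=C/C)c1O)C(=C)C | intermediate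
16 | (4S,6R)-7-hydroxy-8-[(E)-2-methylbut-2-enoyl]-6-(3-methylbut-2-en-1-yl)-6-[(2R)-5-methyl-2-(prop-1-en-2-yl)hex-5-en-1-yl]-4-propyl-3,4-dihydro-2H-chromene-2,5(6H)-dione | C=C(C)CC[C@H](C[C@@]1(CC=C(C)C)C(=O)C2=C(OC(=O)C[C@@H]2CCC)C(C(=O)/C(C)=C/C)=C1O)C(=C)C | intermediate
17 | (4S,6R)-6-(3-methylbut-2-en-1-yl)-6-[(2R)-5-methyl-2-(prop-1-en-2-yl)hex-5-en-1-yl]-4-propyl-3,4-dihydro-2H-chromene-2,5(6H)-dione fused across C7–C8 to a cis-(2'R,3'S)-2',3'-dimethyl-2',3'-dihydro-4'H-pyran-4'-one ring (O1' on C7; C4'=O on C8) | C=C(C)CC[C@H](C[C@@]1(CC=C(C)C)C(=O)C3=C(OC(=O)C[C@@H]3CCC)C2=C1O[C@H](C)[C@H](C)C2=O)C(=C)C | intermediate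
18 | (3S)-3-[(2R,3S,8R)-5-hydroxy-2,3-dimethyl-8-(3-methylbut-2-en-1-yl)-8-[(2R)-5-methyl-2-(prop-1-en-2-yl)hex-5-en-1-yl]-4,7-dioxo-3,4,7,8-tetrahydro-2H-chromen-6-yl]hexanoic acid | C=C(C)CC[C@H](C[C@@]1(CC=C(C)C)C(=O)C([C@@H](CCC)CC(=O)O)=C(O)C2=C1O[C@H](C)[C@H](C)C2=O)C(=C)C | target

**Step count and risks**

Total step count: 11. Longest linear sequence: 8 steps (6 to 18, steps 4 to 11).

Step 10 (proposed new method). What may go wrong: the acidic enol may cyclize without the catalyst during the thermal stage; ring opening and reclosure may drift the methyl pair toward trans; the ion pair may show a weak or reversed facial preference on this new substrate class. Fallback with known chemistry: it sets out from 13 and runs the quinine-catalysed oxa-Michael cyclization (PhCl, rt) on the aromatic o-tigloylphenol, the substrate class for which the cis-selective reaction is established and in which only the 7-OH is ortho to the enone. This gives the aromatic cis-chromanone lactone F1. Its single remaining phenol is O-allylated with 14 [Pd(PPh3)4, THF, 0 °C] to the 1,1-dimethylallyl ether F2. Heating F2 (PhMe, 80 °C, neutral) lets the same lactone-controlled dearomative Claisen rearrangement deliver 17, where the fallback rejoins the route.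

Step 9. What may go wrong: O-allylation of the crowded 5-OH may be slow, may take place at the chelated 7-OH, or may give the linear prenyl ether after re-ionization. Fallback: it sets out from 13 and alkylates carbon directly (LiHMDS, 2.2 equiv, THF, −78 °C, then prenyl bromide, −78 to 0 °C), an alkylative dearomatization of the lithium phenoxide at C6 of the kind known for acylphloroglucinols. It makes no new compound (F0) and comes back at 16, which enters the quinine stage of step 10. Facial control then rests only on approach anti to the pseudo-axial propyl group, with chromatographic removal of the C6 epimer after ring closure.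

Step 8. What may go wrong: the two acidic phenols may protonate the alkylzinc, and oxidative addition and transmetalation at the doubly ortho-substituted, chelated iodoarene may be sluggish, with loss of iodine by reduction as the competing process. Fallback: it sets out from 12 and masks both phenols as triethylsilyl ethers (Et3SiOTf, 2,6-lutidine, CH2Cl2, −40 °C) to give the bis-silyl iodoarene F3. The Negishi coupling is then run with only 1.3 equiv of 5 on this neutral, non-chelating partner to give the bis-silyl coupling product F4. Cleavage of the silyl ethers (HF·pyridine, THF, 0 °C) comes back at 13.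

Further compounds
F1 | step 10 | (4S)-5-hydroxy-6-[(2R)-5-methyl-2-(prop-1-en-2-yl)hex-5-en-1-yl]-4-propyl-3,4-dihydro-2H-chromen-2-one fused across C7–C8 to a cis-(2'R,3'S)-2',3'-dimethyl-2',3'-dihydro-4'H-pyran-4'-one ring (aromatic cis-chromanone lactone) | C=C(C)CC[C@H](Cc1c(O)c2[C@@H](CCC)CC(=O)Oc2c3c1O[C@H](C)[C@H](C)C3=O)C(=C)C
F2 | step 10 | 5-O-(2-methylbut-3-en-2-yl) ether of F1 | C=C(C)CC[C@H](Cc1c(OC(C)(C)C=C)c2[C@@H](CCC)CC(=O)Oc2c3c1O[C@H](C)[C@H](C)C3=O)C(=C)C
F0 | step 9 | none | none
F3 | step 8 | (4S)-6-iodo-8-[(E)-2-methylbut-2-enoyl]-4-propyl-5,7-bis(triethylsilyloxy)-3,4-dihydro-2H-chromen-2-one | O=C1C[C@H](CCC)c2c(O[Si](CC)(CC)CC)c(I)c(O[Si](CC)(CC)CC)c(C(=O)/C(C)=C/C)c2O1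
F4 | step 8 | (4S)-8-[(E)-2-methylbut-2-enoyl]-6-[(2R)-5-methyl-2-(prop-1-en-2-yl)hex-5-en-1-yl]-4-propyl-5,7-bis(triethylsilyloxy)-3,4-dihydro-2H-chromen-2-one | C=C(C)CC[C@H](Cc1c(O[Si](CC)(CC)CC)c2[C@@H](CCC)CC(=O)Oc2c(C(=O)/C(C)=C/C)c1O[Si](CC)(CC)CC)C(=C)C
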